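The data are calculated for substances that don't exist; noise was put on by code.

- Crystals first. You asked for a quick number, and your hunch is that the rate follows G; no earlier run changes G, so that stays a guess, and I read what the earlier east run does show.

| flask | E | Q | G | remark | time | volume of the second phase over the first |
|---|---|---|---|---|---|---|
| east | 35 mM | 45.5 mM | 1.3 mM | run made earlier |  |  |
| flask | 35 mM | 45.5 mM | 0.67 mM |  | 80 min | 1.0 |

east run (percent of the E charged)

| time / min | L / % | Z / % |
|---|---|---|
| 3.00 | 20.0 | 14.3 |
| 6.00 | 34.6 | 29.8 |
| 10.0 | 48.4 | 44.4 |
| 12.0 | 53.7 | 49.7 |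
| 15.0 | 59.7 | 56.0 |

(readings scatter by 0.3 percentage points)

- what is said of L includes Z
- charges count per volume of the first phase; a concentration in a rate is the amount of a species over the volume of its own phase; every rate counts per litre of the first phase
- Z is a solid; its amount is given per volume of the solution
- the earlier runs hold the two phases in the same ratio of volumes as the flask asked about
- no earlier run changes the charge of G; that part of a forecast is a guess

- how much L and Z together there is at 80 min, in percent of the E charged
- concentration of L in solution at 80 min, in percent of saturation

- In the east run, dissolved L is L minus Z. Between 3.00 min and 6.00 min, Z grows by 1.81 mM min⁻¹ while [L] averages 1.84 mM. Between 12.0 min and 15.0 min, it grows by 0.735 mM min⁻¹ at 1.35 mM.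
- Growth of Z in the east run therefore falls with [L] at a slope of 2.19 min⁻¹. Carried down to zero growth, that line reads 1.01 mM. This is c*: the [L] at which Z neither grows nor shrinks, in the usual term the solubility. Above c*, Z grows; below it, while Z is present, Z shrinks. It is a reading, as coarse as the scatter makes it.
- My forecast for the flask, with the rate scaled to G, is 84.5% (78% to 90%) for L and Z together and 104% (100.5% to 112%) of saturation for [L]. My ground for the second: “Solution sits about 4 % above saturation.”
- The flask gives 32.7% for L and Z together and 85.3% of saturation for [L], both lower than forecast.

    G + Q ⇌ J + D (K = 1.47, k = 62.5 M⁻¹ min⁻¹)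
    L → X (k = 0.296 min⁻¹)
    Z ⇌ L, rate k3*(cs3 - [L]) while solid is left; crystals form when [L] > cs3 (solubility = 0.920 mM, k = 1.70 min⁻¹)
    E + J → L + G (k = 679 M⁻¹ min⁻¹)

- At 80.0 min the flask holds X at 67.3% of the E charged, and its [L] is 0.785 mM, lower than c*. That is the side on which the rule has Z shrinking, and Z is down from 49.9% at 40.0 min to 30.4%. The neighbouring flask is the same one charged with 21 mM of E, so there c* is 4.81% of the E charged. At 80.0 min that neighbour holds L at 0.756%, an [L] of 0.159 mM, lower than c*, with X at 99.2% and Z at 0%.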